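Readings and results were generated by integration with constants of no real substance.

At early times the spring run, which is this very flask followed so far, and the dawn run both climb steeply in Z. Their first readings, set against each run's last reading, give rise constants of 2.56 /d for spring and 5.30 /d for dawn, a speed-up of 2.07 that one may take as the effect of temperature; but both runs then level off near the same height, and the dispute is over what that level means.

| setting | spring | dawn | flask |
|---|---|---|---|
| G | 1.5 M | 3 M | 1.5 M |
| E | 1.8 M | 1.8 M | 1.80 M |
| temperature | 50 °C | 56 °C | 50 °C |
| remark | the very flask that is asked about, followed so far | run made earlier |  |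
| time |  |  | 5.0 d |

spring run (percent of the G charged)

| time / d | Z / % |
|---|---|
| 0.833 | 51.5 |
| 1.67 | 56.0 |
| 2.50 | 59.5 |
| 3.00 | 60.1 |
| 4.00 | 58.5 |
| 5.00 | 58.4 |

dawn run (percent of the G charged)

| time / h | Z / % |
|---|---|
| 3.00 | 28.6 |
| 6.00 | 42.8 |
| 10.0 | 52.9 |
| 15.0 | 58.0 |
| 25.0 | 57.5 |
| 40.0 | 59.0 |

(readings scatter by 1 percentage point)

* Z, in percent of the G first charged, at 5.0 d
* the option that brings most further Z ("none" if no option brings more than 2 percentage points) (grey / green / violet / none)
* Z present, with what was taken out counted in, in percent of the G first charged, after green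
* Z present, with what was taken out counted in, in percent of the G first charged, after violet

- grey: change nothing and wait 2.5 d more
- green: at 5.0 d raise the temperature by 20 K, then wait 2.5 d
- violet: at 5.0 d take out 90 % of the Z then present, then wait 2.5 d

- what is taken out of Z is counted as made
- what was read earlier has a scatter of 1 percentage point, one standard deviation
- on the list of suspects stand: G -> Z; Q -> Z; E + Q -> L; G <-> D; G -> Q

The first chemist holds that the plateau is a fixed split of G between parallel paths, a selectivity factor, so that the flask has nothing further to give once G is used. The second looks at the shortfall of Z in the spring flask, 41.6 %, supposes that a slow store might sit inside it, and integrates a first-order release in closed form, so that a store of size s gains s(1 − exp(−kt)) over a wait t. She then asks how fast such a release could run and still hide in the flat tail, and she takes the constant at which the whole shortfall gains just 2 percentage points, two standard deviations, between the spring readings at 3.00 d and 5.00 d: the blind rate 0.0246 /d. At that rate grey could bring 2.5 points, so the tail cannot refuse a gain above the margin of 2 points. Applying the dawn speed-up unchanged to green's 20 K, her own reckoning, which is not the forecast's, gives green 5 points.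

The forecast is the first chemist's: now 59 % (58 % to 60 %), best option none, green 59.5 % (58 % to 62.5 %), violet 59 % (58 % to 60.5 %), on the ground that “The flat tail shows Q→Z is negligible and no slow D reservoir is visible.”

    G → Z (k = 1.79 × 10⁻⁵ /s, Ea = 99.0 kJ/mol)
    Q → Z (k = 1.57 × 10⁻⁵ /s, Ea = 108 kJ/mol)
    E + Q → L (k = 2.97 × 10⁻⁵ /M/s, Ea = 75.0 kJ/mol)
    G ⇌ D (K = 13.0, k = 6.98 × 10⁻⁶ /s, Ea = 120 kJ/mol, ΔH = 34.0 kJ/mol)
    G → Q (k = 1.13 × 10⁻⁵ /s, Ea = 98.0 kJ/mol)
    (constants at 50 °C)

The flask stands at 59.2 %, and the best option is green, which reaches 64.6 %, a gain of 5.4 points. At 5.00 d this flask holds D at 16.2 % beside L at 24.3 %. The first view's small gain holds for this flask over the wait of 2.5 d at 50 °C: grey reaches 60.3 % and violet 60.3 %, each bringing 1 point, less than the margin and less than the blind rate's allowance. Its fixed split does not hold: G stands at 0.243 % at 5.00 d, yet this flask, left at 50 °C to 50.0 d, has Z at 68.8 % and D down to 3.01 %. The dawn flask, left to 5.0 d, goes from 58.9 % to 61.8 %, a gain of 2.9 points, less than the 6.5 points that the blind rate allows it.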